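The data were computed with made-up constants, and the scatter is random.

At 4.00 min, the first reading of the ash flask, the substrate stands at 49%, and at 50.0 min it stands at 51%, a shift of about the size of the scatter. Ash has the charges of the flask asked about, so I must judge what this plateau is and whether it lasts to 2.5 h.

common to all: substrate 0.090 M
- ash: reagent 0.063 M; the very flask that is asked about, followed so far
- cedar: reagent 0.095 M; run made earlier
- flask: reagent 0.0630 M; time 2.5 h

| run | time / min | substrate / % | target / % | isomer of the product / % |
|---|---|---|---|---|
| ash | 4.00 | 49 | 7 | 42 |
| ash | 6.00 | 50 | 9 | 42 |
| ash | 10.0 | 51 | 9 | 40 |
| ash | 15.0 | 48 | 9 | 43 |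
| ash | 25.0 | 47 | 9 | 42 |
| ash | 50.0 | 51 | 10 | 45 |
| cedar | 4.00 | 33 | 10 | 54 |
| cedar | 12.0 | 31 | 13 | 54 |
| cedar | 20.0 | 33 | 9 | 55 |
| cedar | 30.0 | 33 | 13 | 54 |
| cedar | 50.0 | 32 | 13 | 54 |
| cedar | 60.0 | 31 | 11 | 57 |

(readings scatter by 1.5 percentage points)

1. the state of affairs at 2.5 h: stopped, and by what, or still going (the reagent has run out first / forward and back rates have come level / all of the substrate has reacted / it is still moving)
2. share of the substrate used up at 2.5 h
3. target at 2.5 h, in percent of the substrate charged
4. isomer of the product at 2.5 h, in percent of the substrate charged

- what was read earlier has a scatter of 1.5 percentage points, one standard deviation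
- the reaction counts as stopped when no species that holds the substrate changes by six tenths of a point or more over the second half of the time

The ash readings average 49.3% substrate, so 50.7% is lost. Target averages 8.83% and isomer 42.3%, together 51.1%, so I take one substrate and one reagent to make one product. In ash:

products made = 0.0456 M
substrate left = 0.0444 M
reagent left = 0.0174 M

Both partners remain in ash, yet its substrate readings hold level within about their scatter, so I read forward and back rates as level. I carry the balance number, products made divided by substrate left times reagent left (the overall equilibrium constant):

59.0 /M

The weak link is the reagent left, a small difference of larger numbers. So I reforge it on the cedar run, which keeps 32.2% substrate and gives a balance number of 62.1 /M. Solved back for the ash charges, the cedar number gives a conversion of 51.2%. For the flask at 2.5 h I commit to forward and back rates level, a conversion of 50.7%, target 8.83% and isomer 42.3%.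

The forecast says forward and back rates have come level, with conversion 51%, target 9.3% and isomer 42%, on the ground that “Mass action does fit”. Its target stands above mine.

The flask gives forward and back rates have come level at 2.5 h: conversion 50.5%, target 8.28%, isomer 42.2%.

    substrate + reagent ⇌ isomer of the product (K = 48.4 /M, k = 1.59 /M/s)
    substrate + reagent ⇌ target (K = 9.50 /M, k = 4.81 /M/s)

At the start, the forward step to the isomer uses substrate at 0.33 of the rate of the forward step to target, slower, yet the isomer ends above target: thermodynamic control, not kinetic. Applied to the flask's conversion, the balance number gives reagent left at 27.4% of its charge, and the flask holds 28%.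

For a flask like this one but charged with 0.16 M of reagent, the balance number solved for the amount made gives a conversion of 83.4%. The computed flask gives 83.1%.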